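**Retrosynthetic overview**
- The tetralin ring is formed last, by an acid dienone–phenol 1,2-shift: the aryl-bearing carbon moves from the spiro carbon of a spiro[4.5]decadienone to the neighbouring ring carbon (para to OMe), expanding the cyclopentane to the six-membered ring.
- The spiro cyclopentane comes from an open-chain pentaacetate: both phenols are unmasked, base releases a syringyl quinone methide, and the guaiacyl phenoxide attacks it through its para carbon (new step).
- The open chain comes from a trans-2,3-disubstituted γ-butyrolactone (the first, temporary ring) by LiAlH4 reduction and peracetylation; the lactone comes from enolate benzylation (sets C3).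
- The lactone core comes from an L-proline aldol of a protected syringaldehyde with methyl 4-oxobutanoate (sets C2), then NaBH4 and lactonisation.
- Both arenes come from p-cresol by ring bromination, copper-catalysed methoxylation and pivaloylation, with side-chain oxidation (ring C) or side-chain bromination (ring A).

Assumption: one step is one pot with one purification; compounds carried on in the same pot are numbered and marked as not isolated.

**Step 1**
Reactants: 1 4-methylphenol (p-cresol)
Product: 4 3,5-dibromo-4-hydroxybenzaldehyde, via dibromocresol 2 (not isolated), via benzal bromide 3 (not isolated)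
Conditions: Br2 (2.05 equiv), o-dichlorobenzene, 35 °C; Br2 (2.1 equiv), 150–160 °C; then H2O, 100 °C
Reagents that add atoms: bromine BrBr; water O
Why: Electrophilic ring bromination ortho to OH, then thermal radical side-chain dibromination and hydrolysis of the benzal bromide (the technical one-pot cresol-to-hydroxybenzaldehyde process); no stereocentre.

**Step 2**
Reactants: 4 3,5-dibromo-4-hydroxybenzaldehyde
Product: 5 4-hydroxy-3,5-dimethoxybenzaldehyde (syringaldehyde)
Conditions: NaOMe (5 equiv), CuCl (10 mol %), DMF/MeOH, 110 °C; then HCl aq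
Reagents that add atoms: sodium methoxide C[O-].[Na+]
Why: Ullmann-type copper-catalysed methoxylation of both C–Br bonds ortho to the phenoxide, the established route to syringaldehyde.

**Step 3**
Reactants: 5 syringaldehyde
Product: 6 4-formyl-2,6-dimethoxyphenyl pivalate
Conditions: PivCl (1.3 equiv), Et3N, DMAP (cat.), CH2Cl2, 0 °C to rt
Reagents that add atoms: pivaloyl chloride CC(C)(C)C(=O)Cl
Why: O-acylation; the pivalate keeps the aldehyde electrophilic, has no enolisable hydrogen, survives the amide base of step 9 and is removed by LiAlH4 in step 10.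

**Step 4**
Reactants: 6 4-formyl-2,6-dimethoxyphenyl pivalate; 7 methyl 4-oxobutanoate
Product: 9 (4R)-4-{(R)-[3,5-dimethoxy-4-(pivaloyloxy)phenyl](hydroxy)methyl}dihydrofuran-2(3H)-one, via aldol aldehyde 8 (not isolated)
Conditions: 7 (3 equiv), L-proline (30 mol %), DMF, 4 °C; then NaBH4, MeOH, −20 °C; HCl aq work-up
Reagents that add atoms: none
Why: Proline enamine cross-aldol through the Houk–List transition state (anti adduct) sets the lactone stereocentre (future C2, R); NaBH4 reduces the aldehyde and the primary alcohol lactonises onto the methyl ester, while the carbinol centre (R) is temporary.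

**Step 5**
Reactants: 1 4-methylphenol
Product: 10 2-bromo-4-methylphenol
Conditions: Br2 (1.0 equiv), CH2Cl2, 0 °C
Reagents that add atoms: bromine BrBr
Why: Electrophilic aromatic monobromination ortho to OH (para position blocked).

**Step 6**
Reactants: 10 2-bromo-4-methylphenol
Product: 11 2-methoxy-4-methylphenol (creosol)
Conditions: NaOMe (3 equiv), CuBr (10 mol %), DMF/MeOH, 110 °C; then HCl aq
Reagents that add atoms: sodium methoxide C[O-].[Na+]
Why: Ullmann-type copper-catalysed methoxylation of an ortho-bromophenoxide, as in step 2.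

**Step 7**
Reactants: 11 creosol
Product: 12 2-methoxy-4-methylphenyl pivalate
Conditions: PivCl (1.2 equiv), Et3N, DMAP (cat.), CH2Cl2, 0 °C to rt
Reagents that add atoms: pivaloyl chloride CC(C)(C)C(=O)Cl
Why: O-acylation masks the phenol, tempers the ring towards bromine and gives a base-stable ester for step 9.

**Step 8**
Reactants: 12 2-methoxy-4-methylphenyl pivalate
Product: 13 4-(bromomethyl)-2-methoxyphenyl pivalate
Conditions: NBS (1.05 equiv), AIBN (5 mol %), PhCF3, 85 °C
Reagents that add atoms: N-bromosuccinimide O=C1CCC(=O)N1Br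
Why: Wohl–Ziegler radical benzylic bromination, precedented on the analogous creosol acetate.

**Step 9**
Reactants: 9 hydroxy lactone; 13 4-(bromomethyl)-2-methoxyphenyl pivalate
Product: 14 (3R,4R)-4-{(R)-[3,5-dimethoxy-4-(pivaloyloxy)phenyl](hydroxy)methyl}-3-[3-methoxy-4-(pivaloyloxy)benzyl]dihydrofuran-2(3H)-one
Conditions: LiN(SiMe3)2 (2.2 equiv), THF, −78 °C; 13 (1.2 equiv), −78 to −40 °C; NH4Cl aq
Reagents that add atoms: none
Why: Alkoxide–enolate dianion alkylation; the bromide approaches anti to the substituent on the neighbouring ring carbon, giving the 3,4-trans lactone and setting future C3 (R).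

**Step 10**
Reactants: 14 trans-lactone bis-pivalate
Product: 16 (1R,2R,3R)-2-(acetoxymethyl)-1-(4-acetoxy-3,5-dimethoxyphenyl)-3-(4-acetoxy-3-methoxybenzyl)butane-1,4-diyl diacetate, via pentaol 15 (not isolated)
Conditions: LiAlH4 (3 equiv), THF, 0 °C to rt; then pyridine, Ac2O (excess), DMAP (cat.), 0 °C to rt, same pot
Reagents that add atoms: acetic anhydride CC(=O)OC(C)=O
Why: Hydride reduction opens the lactone to the 1,4-diol and cleaves both pivalates, and the aluminium alkoxides and phenoxides are acetylated in situ; no stereocentre is touched.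

**Step 11**
Reactants: 16 pentaacetate
Product: 20 [(1S,2R,3R)-7-hydroxy-1-(4-hydroxy-3,5-dimethoxyphenyl)-6-methoxy-1,2,3,4-tetrahydronaphthalene-2,3-diyl]bis(methylene) diacetate, via bisphenol triacetate 17 (not isolated), via quinone methide 18 (not isolated), via spirodienone 19 (not isolated)
Conditions: pyrrolidine (2.1 equiv), CH2Cl2, 0 °C to rt; dilute to 5 mM, DBU (3 equiv), 0 °C to rt; then CF3CO2H (excess), 0 °C to rt
Reagents that add atoms: none
Why: Proposed new method: pyrrolidine cleaves only the two aryl acetates, DBU then lets the syringyl phenoxide expel the benzylic acetate to give quinone methide 18, which the tethered guaiacyl phenoxide can reach only through its para carbon (Ar1-5 participation, 5-exo 1,6-addition) so that spirodienone 19 forms (loss of ring A aromaticity is paid for by rearomatisation of ring C), and CF3CO2H finally induces the dienone–phenol 1,2-shift of the benzylic carbon C1 to the adjacent ring carbon para to OMe (ring expansion, cyclopentane to tetralin) with the aryl group ending trans to the C2 substituent (equatorial, the outcome of acid cyclisations in this lignan class, also reached if the C1–spiro bond ionises and recloses); the closest known reactions are the Winstein–Baird phenoxide ipso-alkylation to spiro[4.5]decadienones, 1,6-additions of naphthoxides to para-quinone methides and the acid dienone–phenol rearrangement.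

**Compound list**
1 | 4-methylphenol (p-cresol) | Cc1ccc(O)cc1 | starting material
2 | 2,6-dibromo-4-methylphenol | Cc1cc(Br)c(O)c(Br)c1 | intermediate
3 | 2,6-dibromo-4-(dibromomethyl)phenol | BrC(Br)c1cc(Br)c(O)c(Br)c1 | intermediate
4 | 3,5-dibromo-4-hydroxybenzaldehyde | O=Cc1cc(Br)c(O)c(Br)c1 | intermediate
5 | 4-hydroxy-3,5-dimethoxybenzaldehyde (syringaldehyde) | COc1cc(C=O)cc(OC)c1O | intermediate
6 | 4-formyl-2,6-dimethoxyphenyl pivalate | COc1cc(C=O)cc(OC)c1OC(=O)C(C)(C)C | intermediate
7 | methyl 4-oxobutanoate | COC(=O)CCC=O | starting material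
8 | methyl (3S,4R)-4-[3,5-dimethoxy-4-(pivaloyloxy)phenyl]-3-formyl-4-hydroxybutanoate | COC(=O)C[C@H](C=O)[C@@H](O)c1cc(OC)c(OC(=O)C(C)(C)C)c(OC)c1 | intermediate
9 | (4R)-4-{(R)-[3,5-dimethoxy-4-(pivaloyloxy)phenyl](hydroxy)methyl}dihydrofuran-2(3H)-one | O=C1C[C@H](CO1)[C@@H](O)c2cc(OC)c(OC(=O)C(C)(C)C)c(OC)c2 | intermediate
10 | 2-bromo-4-methylphenol | Cc1ccc(O)c(Br)c1 | intermediate
11 | 2-methoxy-4-methylphenol (creosol) | COc1cc(C)ccc1O | intermediate
12 | 2-methoxy-4-methylphenyl pivalate | COc1cc(C)ccc1OC(=O)C(C)(C)C | intermediate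
13 | 4-(bromomethyl)-2-methoxyphenyl pivalate | COc1cc(CBr)ccc1OC(=O)C(C)(C)C | intermediate
14 | (3R,4R)-4-{(R)-[3,5-dimethoxy-4-(pivaloyloxy)phenyl](hydroxy)methyl}-3-[3-methoxy-4-(pivaloyloxy)benzyl]dihydrofuran-2(3H)-one | O=C1[C@H](Cc3ccc(OC(=O)C(C)(C)C)c(OC)c3)[C@H](CO1)[C@@H](O)c2cc(OC)c(OC(=O)C(C)(C)C)c(OC)c2 | intermediate
15 | (1R,2R,3R)-1-(4-hydroxy-3,5-dimethoxyphenyl)-3-(4-hydroxy-3-methoxybenzyl)-2-(hydroxymethyl)butane-1,4-diol | COc1cc(C[C@@H](CO)[C@H](CO)[C@@H](O)c2cc(OC)c(O)c(OC)c2)ccc1O | intermediate
16 | (1R,2R,3R)-2-(acetoxymethyl)-1-(4-acetoxy-3,5-dimethoxyphenyl)-3-(4-acetoxy-3-methoxybenzyl)butane-1,4-diyl diacetate | COc1cc(C[C@@H](COC(C)=O)[C@H](COC(C)=O)[C@@H](OC(C)=O)c2cc(OC)c(OC(C)=O)c(OC)c2)ccc1OC(C)=O | intermediate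
17 | (1R,2R,3R)-2-(acetoxymethyl)-1-(4-hydroxy-3,5-dimethoxyphenyl)-3-(4-hydroxy-3-methoxybenzyl)butane-1,4-diyl diacetate | COc1cc(C[C@@H](COC(C)=O)[C@H](COC(C)=O)[C@@H](OC(C)=O)c2cc(OC)c(O)c(OC)c2)ccc1O | intermediate
18 | (2R,3R)-2-[(3,5-dimethoxy-4-oxocyclohexa-2,5-dien-1-ylidene)methyl]-3-(4-hydroxy-3-methoxybenzyl)butane-1,4-diyl diacetate | COc1cc(C[C@@H](COC(C)=O)[C@H](COC(C)=O)C=C2C=C(OC)C(=O)C(OC)=C2)ccc1O | intermediate
19 | [(1S,2R,3R)-1-(4-hydroxy-3,5-dimethoxyphenyl)-7-methoxy-8-oxospiro[4.5]deca-6,9-diene-2,3-diyl]bis(methylene) diacetate, aryl trans to the C2 acetoxymethyl, both epimers at the spiro carbon C5 | COC1=CC2(C=CC1=O)C[C@@H](COC(C)=O)[C@H](COC(C)=O)[C@H]2c3cc(OC)c(O)c(OC)c3 | intermediate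
20 | [(1S,2R,3R)-7-hydroxy-1-(4-hydroxy-3,5-dimethoxyphenyl)-6-methoxy-1,2,3,4-tetrahydronaphthalene-2,3-diyl]bis(methylene) diacetate | COc1cc2c(cc1O)[C@H](c1cc(OC)c(O)c(OC)c1)[C@@H](COC(C)=O)[C@H](COC(C)=O)C2 | target

**Totals**
Total step count: 11. Longest linear sequence: 7 steps (1, 2, 3, 4, 9, 10, 11 from p-cresol through ring C; equally 5, 6, 7, 8, 9, 10, 11 through ring A).

**Three steps most likely to fail**

Step 11 (the proposed new cascade). The quinone methide may be trapped by amine or acetate before the para-carbon attack, or the dienone may shift with poor regiocontrol; the acid stage should still funnel trapped C1 adducts to 20 by direct closure. The fallback uses known chemistry, sets out from 16 and comes back at 20. Treat 16 with CF3SO3H (10 mol %) in (CF3)2CHOH at rt; with both phenols still acetylated no phenoxide and no dearomatisation are possible, and the benzylic cation closes directly on the ring A carbon para to OMe (classical Friedel–Crafts cyclolignan closure, aryl trans) to give the aryltetralin tetraacetate F1. Pyrrolidine in CH2Cl2 at rt then removes only the two aryl acetates and gives 20.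

Step 10 (one-pot reduction and peracetylation). Once the syringyl pivalate is cleaved, the benzylic C1–O of the aluminate could be lost through a quinone methide and hydride, and acetylating aluminium alkoxides in the pot may be sluggish. The fallback sets out from 14 and comes back at 20. Close the ring first: 14 with CF3SO3H (cat.) in (CF3)2CHOH gives the trans-fused aryltetralin lactone bis-pivalate F2 (α-conidendrin skeleton, C=O on C3 and CH2O on C2 of the tetralin, configuration as in 20). LiAlH4 in THF then reduces the lactone and both pivalates, with no benzylic C–O left to lose, to the tetraol 5-methoxyisolariciresinol F3. Lipase CAL-B with vinyl acetate in THF acetylates only the two primary alcohols and gives 20.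

Step 8 (radical bromination). The electron-rich ring may be brominated in competition with the methyl group. The fallback sets out from 11 and comes back at 13. Oxidise creosol 11 with O2, CoCl2 (cat.), NaOH in MeOH at 60 °C (technical cresol autoxidation) to vanillin F4. PivCl, Et3N and DMAP give 4-formyl-2-methoxyphenyl pivalate F5. NaBH4 in MeOH at 0 °C gives 4-(hydroxymethyl)-2-methoxyphenyl pivalate F6. PBr3 in CH2Cl2 at 0 °C gives 13.

**Further compounds**
F1 | step 11 | [(1S,2R,3R)-7-acetoxy-1-(4-acetoxy-3,5-dimethoxyphenyl)-6-methoxy-1,2,3,4-tetrahydronaphthalene-2,3-diyl]bis(methylene) diacetate | COc1cc2c(cc1OC(C)=O)[C@H](c1cc(OC)c(OC(C)=O)c(OC)c1)[C@@H](COC(C)=O)[C@H](COC(C)=O)C2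
F2 | step 10 | trans-fused aryltetralin γ-lactone bis-pivalate (α-conidendrin skeleton, configuration as in 20) | COc1cc2c(cc1OC(=O)C(C)(C)C)[C@H](c1cc(OC)c(OC(=O)C(C)(C)C)c(OC)c1)[C@@H](COC3=O)[C@H]3C2
F3 | step 10 | (1S,2R,3R)-7-hydroxy-1-(4-hydroxy-3,5-dimethoxyphenyl)-2,3-bis(hydroxymethyl)-6-methoxy-1,2,3,4-tetrahydronaphthalene (5-methoxyisolariciresinol) | COc1cc2c(cc1O)[C@H](c1cc(OC)c(O)c(OC)c1)[C@@H](CO)[C@H](CO)C2
F4 | step 8 | 4-hydroxy-3-methoxybenzaldehyde (vanillin) | COc1cc(C=O)ccc1O
F5 | step 8 | 4-formyl-2-methoxyphenyl pivalate | COc1cc(C=O)ccc1OC(=O)C(C)(C)C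
F6 | step 8 | 4-(hydroxymethyl)-2-methoxyphenyl pivalate | COc1cc(CO)ccc1OC(=O)C(C)(C)C
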